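Remark on the chemistry: aldehyde 22 is assumed to be bought and distilled just before use, because it oligomerises on storage. Abbreviations in names: TES = triethylsilyl, TBS = tert-butyldimethylsilyl, PMB = 4-methoxybenzyl.

## Analysis of the target

The target 41 is a germacranolide. A ten-membered carbocycle (C1–C10) is trans-fused at C6/C7 to an α-methylene-γ-butyrolactone (O6–C12(=O)–C11(=C13H2)–C7). It carries a Z-trisubstituted C4=C5 alkene (methyl C15 on C4), a methyl C14 on C10 and an angelate on O9. Its six stereocentres are 2S,3R,6R,7S,9S,10R: the C2/C3 diol is anti along C1–C4, the C9 oxygen and the C14 methyl are anti along C8–C1, and H6/H7 are trans on the lactone. The α-methylene lactone (a Michael acceptor), the angelate (which isomerises to the tiglate under base or heat) and the allylic C3 carbinol are sensitive and must appear late. The difficulty lies in closing a medium ring that contains a Z alkene while three separated pairs of stereocentres (C2/C3, C6/C7, C9/C10) are set without one pair controlling another. The strategy rests on the C2 carbinol, the C1 methylene and C10: if C14 is read as an exocyclic methylene, C2(OH)–C1H2–C10(=C14H2) is a homoallylic alcohol, the retron of an allylmetal addition to a C2 aldehyde. The 2-substituted allyl unit is symmetric about C10, and the alkene it leaves is flanked by the C9 oxygen, which can later direct hydrogen to C10. The C6/C7 pair maps onto a 4,5-trans-disubstituted butyrolactone available from butenolide 1.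

## Retrosynthetic reasoning

**41 to 37 and 38.** The ester C–O bond at O9 and the two acetal C–O bonds are cut last. The angelate of 38 would not survive enolate chemistry, so 40 is made by acylation of 37 under conditions that do not isomerise the Z ester, and only an acid-labile acetonide then has to be removed.

**37 to 34.** The C11=C13 bond is cut. C13 is added to the lactone enolate of 34 by aminomethylation and elimination. This must follow the hydrogenation, because a conjugated methylene would be reduced with the C10=C14 alkene.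

**34 to 33.** The C10–H and C14–H bonds are cut, so the C14 methyl becomes an exocyclic methylene. The forward reaction must add hydrogen to one face of C10=C14 only; the free allylic O9–H of 33 is the handle, and the C2/C3 diol is tied up as an acetonide so that no second hydroxyl competes.

**33 to 31.** This is a protecting-group change. Both silyl ethers of 31 leave together to give 32, and the vicinal diol alone can form a five-membered acetonide, which frees O9 without a separate deprotection.

**31 to 29.** The C1–C2 bond is cut. It is the only ring bond whose cleavage uses the homoallylic alcohol retron, and it removes the ring and the C2 stereocentre at once. The open chain 29 carries an allylic bromide and an aldehyde. The forward reaction must form the ten-membered ring chemoselectively at the aldehyde, in the presence of the lactone, and add anti to the C3 silyloxy group.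

**29 to 21 and 22.** The C2 aldehyde is traced to the dioxolane of 27, 25 and 24, and the bromide to the PMB ether of 25. The C3–C4 bond is then cut between alkenyl iodide 21 and aldehyde 22. The stereocentre of 22 sets C3 by 1,2-induction, and its terminal carbon is given up in the later glycol cleavage.

**21 to 16 and 17.** The C4=C5 bond is cut. An iodo-olefination of aldehyde 16 with the ylide from 17 gives the Z geometry and the halide needed for the next coupling in one operation.

**16 to 7 and 9.** After adjustment of the oxidation level at C5 (16 from 15 and 14), the C9–C10 bond is cut between aldehyde 7 and alkenyl bromide 9 (from 8). Induction from C7 to C9 would be unreliable, so the C9 configuration is set by a reagent-controlled reduction of enone 12 to 13.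

**7 to 1.** The C7–C8 bond is cut. Conjugate allylation of butenolide 2 with 3, trans to the C5 substituent, gives 5 and sets C7 from the C6 centre of 1. Ozonolysis then trims the allyl group to the C9 aldehyde.

## Alternatives that were turned down

**Alternative 1:** The ten-membered ring is hidden in a cis-fused bicyclo[4.4.0]decane by an extra C4–C9 bond. In the forward key step a tertiary C9 alkoxide, made with a strong alkoxide base, pushes out a C5 sulfonate with loss of the central bond (Grob fragmentation) and gives the Z-cyclodecenone A1.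
- For it: the ring is formed without a macrocyclisation, and the Z geometry follows stereospecifically from the antiperiplanar arrangement. On both points it is stronger than the chosen route.
- Against it: the fragmentation substrate needs a quaternary C4, a tertiary C9 carbinol and the lactone on one decalin, with every centre in the right relative sense. The basic conditions threaten the lactone and the C10 centre, which becomes α to the new ketone. The C9 ketone of A1 must then be reduced to 9S in a medium ring without a control element.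
- Comparison: the chosen route is shorter and sets C9 by a catalyst before the ring exists, and it takes C6/C7 from the chiral pool. It gives up the guaranteed ring formation in exchange.

**Alternative 2:** The C6–C7 bond is cut, and the ring is expanded in the reverse sense to a thirteen-membered bis-allylic ether (O6 bonded to C13). In the forward step an amide base removes a C6 proton and a [2,3]-Wittig shift contracts the ring to the ten-membered alcohol A2, which has the exocyclic C11=C13 methylene.
- For it: the carbon–carbon bond forms in a pre-organised sigmatropic step, and the C6 hydroxyl and the C13 methylene of the lactone appear together. In mapping onto the methylene lactone it is as strong as or stronger than the chosen route.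
- Against it: two stereocentres (C6 and C7) are created in a transannular transition state. Deprotonation must choose C6 over C13, a [1,2]-shift competes, and the Z allyl anion can lose its geometry. C12 of A2 must still be oxidised and lactonised, and the ether ring itself needs a macrocyclisation.
- Comparison: the chosen route buys C6 and C7 with the starting material and leaves only C2 to the ring-forming step.

**Alternative 3:** The C7–C8 bond is cut. A primary C8 radical, generated from an iodide by a tin-centred radical, adds to C7 of a 3-(stannylmethyl)butenolide, and loss of the stannyl radical leaves the methylene lactone A3.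
- For it: the ring and the α-methylene lactone are formed together, C10 is already a methyl stereocentre, and the endgame is shorter than in the chosen route.
- Against it: addition of an unactivated primary radical in a ten-membered closure is slow, so intramolecular hydrogen transfer from α-oxy and allylic positions and intermolecular addition compete. The acid-labile allylstannane has to be carried through the assembly of the whole chain. C6 can then no longer come from a simple butenolide.
- Comparison: the chosen closure is a polar carbonyl addition templated by chromium–oxygen coordination, with precedent for this ring size. It pays for that with the steps after the ring closure.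

Key step: step 17

## Route

**Step 1**
Reactants: 1 (S)-5-(hydroxymethyl)furan-2(5H)-one
Product: 2 (S)-5-[(triethylsilyloxy)methyl]furan-2(5H)-one
Conditions: Et3SiCl, imidazole, CH2Cl2, 0 °C
Reagents that add atoms: chlorotriethylsilane, CC[Si](CC)(CC)Cl
Why: Silylation of the primary alcohol; the TES ether shields one face of the butenolide and can later be removed beside a secondary TBS ether.

**Step 2**
Reactants: 2 (S)-5-[(triethylsilyloxy)methyl]furan-2(5H)-one; 3 allylmagnesium bromide
Product: 5 (4S,5S)-4-allyl-5-[(triethylsilyloxy)methyl]dihydrofuran-2(3H)-one, via trimethylsilyl ketene acetal 4 (not isolated)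
Conditions: allylMgBr, CuBr·SMe2, Me3SiCl, THF, −78 °C; aq NH4Cl
Reagents that add atoms: none
Why: Copper-mediated conjugate allylation accelerated by Me3SiCl, which traps the enolate as ketene acetal 4 and suppresses 1,2-addition. The allyl group enters anti to the C5 substituent of the planar butenolide, which sets C7 (4S) trans to C6.

**Step 3**
Reactants: 5 (4S,5S)-4-allyl-5-[(triethylsilyloxy)methyl]dihydrofuran-2(3H)-one
Product: 7 2-[(2S,3S)-5-oxo-2-[(triethylsilyloxy)methyl]tetrahydrofuran-3-yl]acetaldehyde, via ozonide 6 (not isolated)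
Conditions: O3, CH2Cl2, −78 °C; PPh3, −78 °C to rt
Reagents that add atoms: ozone, [O-][O+]=O
Why: Ozonolysis with reductive work-up cuts the only alkene and leaves the C9 aldehyde; silyl ether and lactone are inert.

**Step 4**
Reactants: 8 2-bromoprop-2-en-1-ol
Product: 9 1-[(2-bromoallyloxy)methyl]-4-methoxybenzene
Conditions: NaH, 4-methoxybenzyl chloride, Bu4NI (cat.), THF, 0 °C to rt
Reagents that add atoms: 4-methoxybenzyl chloride, COc1ccc(CCl)cc1
Why: Williamson ether synthesis; the PMB ether masks the future C1 bromide and can be removed oxidatively beside silyl ethers.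

**Step 5**
Reactants: 7 2-[(2S,3S)-5-oxo-2-[(triethylsilyloxy)methyl]tetrahydrofuran-3-yl]acetaldehyde; 9 1-[(2-bromoallyloxy)methyl]-4-methoxybenzene
Product: 11 (4S,5S)-4-[2-hydroxy-3-[(PMB-oxy)methyl]but-3-en-1-yl]-5-[(TES-oxy)methyl]dihydrofuran-2(3H)-one (C9 epimers), via alkenylchromium dichloride 10 (not isolated)
Conditions: CrCl2, NiCl2 (cat.), DMSO, rt
Reagents that add atoms: none
Why: Nozaki–Hiyama–Kishi coupling: zerovalent nickel inserts into the C–Br bond, the alkenyl group passes to trivalent chromium and adds to the aldehyde only, not to the lactone. The C9 epimer mixture is acceptable because the next step removes this centre.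

**Step 6**
Reactants: 11 (4S,5S)-4-[2-hydroxy-3-[(PMB-oxy)methyl]but-3-en-1-yl]-5-[(TES-oxy)methyl]dihydrofuran-2(3H)-one
Product: 12 (4S,5S)-4-[3-[(PMB-oxy)methyl]-2-oxobut-3-en-1-yl]-5-[(TES-oxy)methyl]dihydrofuran-2(3H)-one
Conditions: Dess–Martin periodinane, CH2Cl2, 0 °C to rt
Reagents that add atoms: none
Why: Dess–Martin oxidation of the allylic alcohol under near-neutral conditions; the α-methylene ketone is used without storage.

**Step 7**
Reactants: 12 (4S,5S)-4-[3-[(PMB-oxy)methyl]-2-oxobut-3-en-1-yl]-5-[(TES-oxy)methyl]dihydrofuran-2(3H)-one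
Product: 13 (4S,5S)-4-[(2S)-2-hydroxy-3-[(PMB-oxy)methyl]but-3-en-1-yl]-5-[(TES-oxy)methyl]dihydrofuran-2(3H)-one
Conditions: (R)-2-methyl-CBS-oxazaborolidine [(R)-1-methyl-3,3-diphenyltetrahydro-1H,3H-pyrrolo[1,2-c][1,3,2]oxazaborole] (20 mol%), catecholborane, toluene, −78 °C
Reagents that add atoms: none
Why: Corey–Bakshi–Shibata reduction: the α-branched alkenyl group acts as the large substituent and the CH2 chain as the small one, so the (R)-catalyst should deliver hydride to give the 9S alcohol under reagent control. At −78 °C neither the lactone nor the alkene is touched.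

**Step 8**
Reactants: 13 (4S,5S)-4-[(2S)-2-hydroxy-3-[(PMB-oxy)methyl]but-3-en-1-yl]-5-[(TES-oxy)methyl]dihydrofuran-2(3H)-one
Product: 14 (4S,5S)-4-[(2S)-2-(TBS-oxy)-3-[(PMB-oxy)methyl]but-3-en-1-yl]-5-[(TES-oxy)methyl]dihydrofuran-2(3H)-one
Conditions: TBSOTf, 2,6-lutidine, CH2Cl2, −78 to 0 °C
Reagents that add atoms: tert-butyldimethylsilyl trifluoromethanesulfonate, CC(C)(C)[Si](C)(C)OS(=O)(=O)C(F)(F)F
Why: Silylation of the hindered secondary allylic alcohol with the silyl triflate; the lactone is not enolised by 2,6-lutidine.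

**Step 9**
Reactants: 14 (4S,5S)-4-[(2S)-2-(TBS-oxy)-3-[(PMB-oxy)methyl]but-3-en-1-yl]-5-[(TES-oxy)methyl]dihydrofuran-2(3H)-one
Product: 15 (4S,5S)-4-[(2S)-2-(TBS-oxy)-3-[(PMB-oxy)methyl]but-3-en-1-yl]-5-(hydroxymethyl)dihydrofuran-2(3H)-one
Conditions: PPTS (cat.), MeOH/CH2Cl2, 0 °C
Reagents that add atoms: none
Why: Acid-catalysed methanolysis cleaves the primary TES ether much faster than the hindered secondary TBS ether; PMB ether and lactone are stable.

**Step 10**
Reactants: 15 (4S,5S)-4-[(2S)-2-(TBS-oxy)-3-[(PMB-oxy)methyl]but-3-en-1-yl]-5-(hydroxymethyl)dihydrofuran-2(3H)-one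
Product: 16 (2S,3S)-3-[(2S)-2-(TBS-oxy)-3-[(PMB-oxy)methyl]but-3-en-1-yl]-5-oxotetrahydrofuran-2-carbaldehyde
Conditions: Dess–Martin periodinane, CH2Cl2, 0 °C
Reagents that add atoms: none
Why: Dess–Martin oxidation gives the α-acyloxy aldehyde without base, so C6 is not epimerised; the crude aldehyde goes straight into the olefination.

**Step 11**
Reactants: 16 (2S,3S)-3-[(2S)-2-(TBS-oxy)-3-[(PMB-oxy)methyl]but-3-en-1-yl]-5-oxotetrahydrofuran-2-carbaldehyde; 17 ethyltriphenylphosphonium iodide
Product: 21 (4S,5S)-4-[(2S)-2-(TBS-oxy)-3-[(PMB-oxy)methyl]but-3-en-1-yl]-5-[(Z)-2-iodoprop-1-en-1-yl]dihydrofuran-2(3H)-one, via ethylidenetriphenylphosphorane 18 (not isolated), via (1-iodoethyl)triphenylphosphonium iodide 19 (not isolated), via (1-iodoethylidene)triphenylphosphorane 20 (not isolated)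
Conditions: 17, n-BuLi, THF, 0 °C; I2, −78 °C; NaN(SiMe3)2, −78 to −20 °C; then 16, −78 °C
Reagents that add atoms: iodine, II
Why: Stork–Zhao-type Wittig iodo-olefination: the α-iodo ylide reacts under kinetic control through the cis oxaphosphetane, which places iodine cis to the C6 substituent (Z). The ylide is formed before the aldehyde is added, so the lactone and the C6 centre see no free strong base.

**Step 12**
Reactants: 21 (4S,5S)-4-[(2S)-2-(TBS-oxy)-3-[(PMB-oxy)methyl]but-3-en-1-yl]-5-[(Z)-2-iodoprop-1-en-1-yl]dihydrofuran-2(3H)-one; 22 (S)-2,2-dimethyl-1,3-dioxolane-4-carbaldehyde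
Product: 24 (4S,5S)-4-[(2S)-2-(TBS-oxy)-3-[(PMB-oxy)methyl]but-3-en-1-yl]-5-[(1Z,3R)-3-[(4S)-2,2-dimethyl-1,3-dioxolan-4-yl]-3-hydroxy-2-methylprop-1-en-1-yl]dihydrofuran-2(3H)-one, via alkenylchromium dichloride 23 (not isolated)
Conditions: CrCl2, NiCl2 (cat.), DMSO, rt
Reagents that add atoms: none
Why: Nozaki–Hiyama–Kishi coupling, which keeps the geometry of a trisubstituted alkenyl iodide and tolerates the lactone. The alkenylchromium adds to 22 in the Felkin–Anh sense, anti to the dioxolane C–O bond, which should give the 3R (anti) alcohol as the main isomer; the minor epimer is removed by chromatography.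

**Step 13**
Reactants: 24 (4S,5S)-4-[(2S)-2-(TBS-oxy)-3-[(PMB-oxy)methyl]but-3-en-1-yl]-5-[(1Z,3R)-3-[(4S)-2,2-dimethyl-1,3-dioxolan-4-yl]-3-hydroxy-2-methylprop-1-en-1-yl]dihydrofuran-2(3H)-one
Product: 25 (4S,5S)-4-[(2S)-2-(TBS-oxy)-3-[(PMB-oxy)methyl]but-3-en-1-yl]-5-[(1Z,3R)-3-(TBS-oxy)-3-[(4S)-2,2-dimethyl-1,3-dioxolan-4-yl]-2-methylprop-1-en-1-yl]dihydrofuran-2(3H)-one
Conditions: TBSOTf, 2,6-lutidine, CH2Cl2, −78 to 0 °C
Reagents that add atoms: tert-butyldimethylsilyl trifluoromethanesulfonate, CC(C)(C)[Si](C)(C)OS(=O)(=O)C(F)(F)F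
Why: Silylation of the flanked allylic alcohol; the bulky, non-chelating silyl ether at O3 is the control element for the key step, and the isopropylidene ketal is stable to the buffered triflate.

**Step 14**
Reactants: 25 (4S,5S)-4-[(2S)-2-(TBS-oxy)-3-[(PMB-oxy)methyl]but-3-en-1-yl]-5-[(1Z,3R)-3-(TBS-oxy)-3-[(4S)-2,2-dimethyl-1,3-dioxolan-4-yl]-2-methylprop-1-en-1-yl]dihydrofuran-2(3H)-one
Product: 26 (4S,5S)-4-[(2S)-2-(TBS-oxy)-3-(hydroxymethyl)but-3-en-1-yl]-5-[(1Z,3R)-3-(TBS-oxy)-3-[(4S)-2,2-dimethyl-1,3-dioxolan-4-yl]-2-methylprop-1-en-1-yl]dihydrofuran-2(3H)-one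
Conditions: DDQ, CH2Cl2/pH 7 buffer, 0 °C
Reagents that add atoms: none
Why: Oxidative cleavage of the PMB ether under buffered neutral conditions; silyl ethers, acetonide and lactone are untouched, and a small excess of oxidant at 0 °C avoids oxidation of the allylic alcohol.

**Step 15**
Reactants: 26 (4S,5S)-4-[(2S)-2-(TBS-oxy)-3-(hydroxymethyl)but-3-en-1-yl]-5-[(1Z,3R)-3-(TBS-oxy)-3-[(4S)-2,2-dimethyl-1,3-dioxolan-4-yl]-2-methylprop-1-en-1-yl]dihydrofuran-2(3H)-one
Product: 27 (4S,5S)-4-[(2S)-3-(bromomethyl)-2-(TBS-oxy)but-3-en-1-yl]-5-[(1Z,3R)-3-(TBS-oxy)-3-[(4S)-2,2-dimethyl-1,3-dioxolan-4-yl]-2-methylprop-1-en-1-yl]dihydrofuran-2(3H)-one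
Conditions: CBr4, PPh3, CH2Cl2, 0 °C
Reagents that add atoms: carbon tetrabromide, BrC(Br)(Br)Br
Why: Appel bromination of the primary allylic alcohol under neutral conditions; allylic transposition would give the same bromide because the allyl unit is symmetric.

**Step 16**
Reactants: 27 (4S,5S)-4-[(2S)-3-(bromomethyl)-2-(TBS-oxy)but-3-en-1-yl]-5-[(1Z,3R)-3-(TBS-oxy)-3-[(4S)-2,2-dimethyl-1,3-dioxolan-4-yl]-2-methylprop-1-en-1-yl]dihydrofuran-2(3H)-one
Product: 29 (2R,3Z)-4-[(2S,3S)-3-[(2S)-3-(bromomethyl)-2-(TBS-oxy)but-3-en-1-yl]-5-oxotetrahydrofuran-2-yl]-2-(TBS-oxy)-3-methylbut-3-enal, via diol 28 (not isolated)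
Conditions: H5IO6, EtOAc, rt
Reagents that add atoms: none
Why: Periodic acid hydrolyses the terminal acetonide and cleaves the freed glycol in the same flask; secondary silyl ethers, the allylic bromide and the lactone are inert. The aldehyde is used at once because C3 is allylic and α to the carbonyl.

**Step 17**
Reactants: 29 (2R,3Z)-4-[(2S,3S)-3-[(2S)-3-(bromomethyl)-2-(TBS-oxy)but-3-en-1-yl]-5-oxotetrahydrofuran-2-yl]-2-(TBS-oxy)-3-methylbut-3-enal
Product: 31 (2S,3R,6S,7S,9S)-3,9-bis(TBS-oxy)-2-hydroxygermacra-4Z,10(14)-dien-12,6-olide, via allylchromium dichloride 30 (not isolated)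
Conditions: CrCl2 (excess), THF, rt, slow addition of 29 at high dilution (about 0.003 M)
Reagents that add atoms: none
Why: Two equivalents of divalent chromium reduce the allylic C–Br bond by two single-electron transfers to the trivalent allylchromium species 30, whose two CH2 termini interconvert by metal shift about C10. It adds to the aldehyde through a six-membered chair-like transition state with chromium on the carbonyl oxygen and with allyl transposition, which forms C1–C2 and leaves C10=C14 exocyclic; the closest known reaction type is the intramolecular Nozaki–Hiyama (Barbier-type) allylation used to close ten-membered and larger carbocycles. The ring closes in a 10-exo-trig mode with respect to the carbonyl group. The new C2 centre is controlled by the C3 silyloxy group: in the Felkin–Anh arrangement the C3–O bond is antiperiplanar to the incoming carbon and the nucleophile passes the C3 hydrogen, which gives the 2,3-anti (2S) alcohol, while the bulky silyl ether suppresses the chelate that would lead to the syn isomer. The step needs addition to the aldehyde and not to the lactone (allylchromium reagents do not add to esters), ring closure over intermolecular coupling (slow addition at high dilution) and no epimerisation at C3 (neutral, non-basic medium). The regiochemistry of the allyl unit is not an issue, because either terminus gives the same product.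

**Step 18**
Reactants: 31 (2S,3R,6S,7S,9S)-3,9-bis(TBS-oxy)-2-hydroxygermacra-4Z,10(14)-dien-12,6-olide
Product: 32 (2S,3R,6S,7S,9S)-2,3,9-trihydroxygermacra-4Z,10(14)-dien-12,6-olide
Conditions: HF·pyridine, pyridine, THF, 0 °C to rt
Reagents that add atoms: none
Why: Buffered fluoride cleavage of both secondary silyl ethers; the weakly acidic medium avoids the acyl migration that a basic fluoride source could cause at the lactone.

**Step 19**
Reactants: 32 (2S,3R,6S,7S,9S)-2,3,9-trihydroxygermacra-4Z,10(14)-dien-12,6-olide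
Product: 33 (2S,3R,6S,7S,9S)-9-hydroxy-2,3-(isopropylidenedioxy)germacra-4Z,10(14)-dien-12,6-olide
Conditions: Me2C(OMe)2, PPTS (cat.), CH2Cl2, rt
Reagents that add atoms: 2,2-dimethoxypropane, COC(C)(C)OC
Why: Transketalisation: only the vicinal C2/C3 diol can form a five-membered dioxolane, so O9 stays free without a separate deprotection.

**Step 20**
Reactants: 33 (2S,3R,6S,7S,9S)-9-hydroxy-2,3-(isopropylidenedioxy)germacra-4Z,10(14)-dien-12,6-olide
Product: 34 (2S,3R,6S,7S,9S,10R)-9-hydroxy-2,3-(isopropylidenedioxy)germacr-4Z-en-12,6-olide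
Conditions: [Rh(nbd)(dppb)]BF4 (10 mol%), H2 (about 50 bar), CH2Cl2, rt
Reagents that add atoms: none
Why: Hydroxyl-directed hydrogenation: the cationic rhodium centre binds O9–H and the adjacent 1,1-disubstituted alkene and transfers hydrogen within this chelate. With the C9–H bond near the alkene plane (least allylic 1,2-strain), delivery from the hydroxyl face should give the 9,10-anti, 10R methyl. The trisubstituted C4=C5 alkene has no free hydroxyl nearby and is not reduced, and high pressure suppresses alkene migration.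

**Step 21**
Reactants: 34 (2S,3R,6S,7S,9S,10R)-9-hydroxy-2,3-(isopropylidenedioxy)germacr-4Z-en-12,6-olide
Product: 35 (2S,3R,6S,7S,9S,10R)-13-(dimethylamino)-9-hydroxy-2,3-(isopropylidenedioxy)germacr-4Z-en-12,6-olide (C11 epimers)
Conditions: LiN(i-Pr)2 (3 equiv), THF, −78 °C; CH2=NMe2+ I−, −78 to 0 °C
Reagents that add atoms: Eschenmoser's salt (N,N-dimethylmethyleneiminium iodide), C=[N+](C)C.[I-]
Why: Mannich-type aminomethylation of the lactone enolate formed as the alkoxide–enolate dianion; adding 34 to excess base makes enolisation faster than any attack of the O9 alkoxide on the lactone. The C11 configuration is irrelevant because it is removed in the next step.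

**Step 22**
Reactants: 35 (2S,3R,6S,7S,9S,10R)-13-(dimethylamino)-9-hydroxy-2,3-(isopropylidenedioxy)germacr-4Z-en-12,6-olide
Product: 37 (2S,3R,6R,7S,9S,10R)-9-hydroxy-2,3-(isopropylidenedioxy)germacra-4Z,11(13)-dien-12,6-olide, via trimethylammonium iodide 36 (not isolated)
Conditions: MeI, MeOH, rt; then NaHCO3, CH2Cl2/H2O, rt
Reagents that add atoms: none
Why: Quaternisation and mild-base Hofmann-type elimination give the α-methylene lactone; the free secondary alcohol is not methylated under neutral conditions. The C6 descriptor changes from S to R only because C11 gains priority.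

**Step 23**
Reactants: 37 (2S,3R,6R,7S,9S,10R)-9-hydroxy-2,3-(isopropylidenedioxy)germacra-4Z,11(13)-dien-12,6-olide; 38 angelic acid [(Z)-2-methylbut-2-enoic acid]
Product: 40 (2S,3R,6R,7S,9S,10R)-9-(angeloyloxy)-2,3-(isopropylidenedioxy)germacra-4Z,11(13)-dien-12,6-olide, via angelic 2,4,6-trichlorobenzoic anhydride 39 (not isolated)
Conditions: 38, 2,4,6-Cl3C6H2COCl, Et3N, toluene, rt; then 37, 80 °C
Reagents that add atoms: none
Why: Yamaguchi-type mixed-anhydride esterification run without a nucleophilic pyridine catalyst, the conditions under which angelates form without isomerisation to tiglates. The hindered aroyl carbonyl directs the alcohol to the angeloyl carbonyl.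

**Step 24**
Reactants: 40 (2S,3R,6R,7S,9S,10R)-9-(angeloyloxy)-2,3-(isopropylidenedioxy)germacra-4Z,11(13)-dien-12,6-olide
Product: 41 (2S,3R,6R,7S,9S,10R)-9-(angeloyloxy)-2,3-dihydroxygermacra-4Z,11(13)-dien-12,6-olide (target)
Conditions: AcOH/H2O (4:1), 40 °C
Reagents that add atoms: none
Why: Mild acid hydrolysis of the acetonide; the angelate, the α-methylene lactone and the allylic C3 alcohol tolerate aqueous acetic acid, and no nucleophilic solvent is present that could add to the methylene lactone.

## Compound list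

1 | (S)-5-(hydroxymethyl)furan-2(5H)-one | OC[C@H]1OC(=O)C=C1 | starting material
2 | (S)-5-[(triethylsilyloxy)methyl]furan-2(5H)-one | CC[Si](CC)(CC)OC[C@H]1OC(=O)C=C1 | intermediate
3 | allylmagnesium bromide | C=CC[Mg]Br | starting material
4 | [(4S,5S)-4-allyl-5-[(TES-oxy)methyl]-4,5-dihydrofuran-2-yl]oxytrimethylsilane (trimethylsilyl ketene acetal) | C=CC[C@H]1C=C(O[Si](C)(C)C)O[C@@H]1CO[Si](CC)(CC)CC | intermediate
5 | (4S,5S)-4-allyl-5-[(triethylsilyloxy)methyl]dihydrofuran-2(3H)-one | C=CC[C@H]1CC(=O)O[C@@H]1CO[Si](CC)(CC)CC | intermediate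
6 | ozonide of 5 (1,2,4-trioxolane on the former allyl terminus, epimers) | O1OC(C[C@H]2CC(=O)O[C@@H]2CO[Si](CC)(CC)CC)OC1 | intermediate
7 | 2-[(2S,3S)-5-oxo-2-[(triethylsilyloxy)methyl]tetrahydrofuran-3-yl]acetaldehyde | O=CC[C@H]1CC(=O)O[C@@H]1CO[Si](CC)(CC)CC | intermediate
8 | 2-bromoprop-2-en-1-ol | OCC(Br)=C | starting material
9 | 1-[(2-bromoallyloxy)methyl]-4-methoxybenzene | C=C(Br)COCc1ccc(OC)cc1 | intermediate
10 | [3-(PMB-oxy)prop-1-en-2-yl]chromium dichloride | C=C([Cr](Cl)Cl)COCc1ccc(OC)cc1 | intermediate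
11 | (4S,5S)-4-[2-hydroxy-3-[(PMB-oxy)methyl]but-3-en-1-yl]-5-[(TES-oxy)methyl]dihydrofuran-2(3H)-one (C9 epimers) | C=C(COCc1ccc(OC)cc1)C(O)C[C@H]1CC(=O)O[C@@H]1CO[Si](CC)(CC)CC | intermediate
12 | (4S,5S)-4-[3-[(PMB-oxy)methyl]-2-oxobut-3-en-1-yl]-5-[(TES-oxy)methyl]dihydrofuran-2(3H)-one | C=C(COCc1ccc(OC)cc1)C(=O)C[C@H]1CC(=O)O[C@@H]1CO[Si](CC)(CC)CC | intermediate
13 | (4S,5S)-4-[(2S)-2-hydroxy-3-[(PMB-oxy)methyl]but-3-en-1-yl]-5-[(TES-oxy)methyl]dihydrofuran-2(3H)-one | C=C(COCc1ccc(OC)cc1)[C@@H](O)C[C@H]1CC(=O)O[C@@H]1CO[Si](CC)(CC)CC | intermediate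
14 | (4S,5S)-4-[(2S)-2-(TBS-oxy)-3-[(PMB-oxy)methyl]but-3-en-1-yl]-5-[(TES-oxy)methyl]dihydrofuran-2(3H)-one | C=C(COCc1ccc(OC)cc1)[C@@H](O[Si](C)(C)C(C)(C)C)C[C@H]1CC(=O)O[C@@H]1CO[Si](CC)(CC)CC | intermediate
15 | (4S,5S)-4-[(2S)-2-(TBS-oxy)-3-[(PMB-oxy)methyl]but-3-en-1-yl]-5-(hydroxymethyl)dihydrofuran-2(3H)-one | C=C(COCc1ccc(OC)cc1)[C@@H](O[Si](C)(C)C(C)(C)C)C[C@H]1CC(=O)O[C@@H]1CO | intermediate
16 | (2S,3S)-3-[(2S)-2-(TBS-oxy)-3-[(PMB-oxy)methyl]but-3-en-1-yl]-5-oxotetrahydrofuran-2-carbaldehyde | C=C(COCc1ccc(OC)cc1)[C@@H](O[Si](C)(C)C(C)(C)C)C[C@H]1CC(=O)O[C@@H]1C=O | intermediate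
17 | ethyltriphenylphosphonium iodide | CC[P+](c1ccccc1)(c1ccccc1)c1ccccc1.[I-] | starting material
18 | ethylidenetriphenylphosphorane | CC=P(c1ccccc1)(c1ccccc1)c1ccccc1 | intermediate
19 | (1-iodoethyl)triphenylphosphonium iodide | CC(I)[P+](c1ccccc1)(c1ccccc1)c1ccccc1.[I-] | intermediate
20 | (1-iodoethylidene)triphenylphosphorane | CC(I)=P(c1ccccc1)(c1ccccc1)c1ccccc1 | intermediate
21 | (4S,5S)-4-[(2S)-2-(TBS-oxy)-3-[(PMB-oxy)methyl]but-3-en-1-yl]-5-[(Z)-2-iodoprop-1-en-1-yl]dihydrofuran-2(3H)-one | C=C(COCc1ccc(OC)cc1)[C@@H](O[Si](C)(C)C(C)(C)C)C[C@H]1CC(=O)O[C@@H]1/C=C(/C)I | intermediate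
22 | (S)-2,2-dimethyl-1,3-dioxolane-4-carbaldehyde | O=C[C@@H]1COC(C)(C)O1 | starting material
23 | alkenylchromium dichloride from 21 (chromium in place of iodine) | C=C(COCc1ccc(OC)cc1)[C@@H](O[Si](C)(C)C(C)(C)C)C[C@H]1CC(=O)O[C@@H]1/C=C(/C)[Cr](Cl)Cl | intermediate
24 | (4S,5S)-4-[(2S)-2-(TBS-oxy)-3-[(PMB-oxy)methyl]but-3-en-1-yl]-5-[(1Z,3R)-3-[(4S)-2,2-dimethyl-1,3-dioxolan-4-yl]-3-hydroxy-2-methylprop-1-en-1-yl]dihydrofuran-2(3H)-one | C=C(COCc1ccc(OC)cc1)[C@@H](O[Si](C)(C)C(C)(C)C)C[C@H]1CC(=O)O[C@@H]1/C=C(/C)[C@@H](O)[C@@H]2COC(C)(C)O2 | intermediate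
25 | 3-O-TBS ether of 24 | C=C(COCc1ccc(OC)cc1)[C@@H](O[Si](C)(C)C(C)(C)C)C[C@H]1CC(=O)O[C@@H]1/C=C(/C)[C@@H](O[Si](C)(C)C(C)(C)C)[C@@H]2COC(C)(C)O2 | intermediate
26 | (4S,5S)-4-[(2S)-2-(TBS-oxy)-3-(hydroxymethyl)but-3-en-1-yl]-5-[(1Z,3R)-3-(TBS-oxy)-3-[(4S)-2,2-dimethyl-1,3-dioxolan-4-yl]-2-methylprop-1-en-1-yl]dihydrofuran-2(3H)-one | C=C(CO)[C@@H](O[Si](C)(C)C(C)(C)C)C[C@H]1CC(=O)O[C@@H]1/C=C(/C)[C@@H](O[Si](C)(C)C(C)(C)C)[C@@H]2COC(C)(C)O2 | intermediate
27 | (4S,5S)-4-[(2S)-3-(bromomethyl)-2-(TBS-oxy)but-3-en-1-yl]-5-[(1Z,3R)-3-(TBS-oxy)-3-[(4S)-2,2-dimethyl-1,3-dioxolan-4-yl]-2-methylprop-1-en-1-yl]dihydrofuran-2(3H)-one | C=C(CBr)[C@@H](O[Si](C)(C)C(C)(C)C)C[C@H]1CC(=O)O[C@@H]1/C=C(/C)[C@@H](O[Si](C)(C)C(C)(C)C)[C@@H]2COC(C)(C)O2 | intermediate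
28 | (4S,5S)-4-[(2S)-3-(bromomethyl)-2-(TBS-oxy)but-3-en-1-yl]-5-[(1Z,3R,4S)-3-(TBS-oxy)-4,5-dihydroxy-2-methylpent-1-en-1-yl]dihydrofuran-2(3H)-one | C=C(CBr)[C@@H](O[Si](C)(C)C(C)(C)C)C[C@H]1CC(=O)O[C@@H]1/C=C(/C)[C@@H](O[Si](C)(C)C(C)(C)C)[C@@H](O)CO | intermediate
29 | (2R,3Z)-4-[(2S,3S)-3-[(2S)-3-(bromomethyl)-2-(TBS-oxy)but-3-en-1-yl]-5-oxotetrahydrofuran-2-yl]-2-(TBS-oxy)-3-methylbut-3-enal | C=C(CBr)[C@@H](O[Si](C)(C)C(C)(C)C)C[C@H]1CC(=O)O[C@@H]1/C=C(/C)[C@@H](O[Si](C)(C)C(C)(C)C)C=O | intermediate
30 | allylchromium dichloride from 29 (CrCl2 on C1 in place of bromine) | C=C(C[Cr](Cl)Cl)[C@@H](O[Si](C)(C)C(C)(C)C)C[C@H]1CC(=O)O[C@@H]1/C=C(/C)[C@@H](O[Si](C)(C)C(C)(C)C)C=O | intermediate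
31 | (2S,3R,6S,7S,9S)-3,9-bis(TBS-oxy)-2-hydroxygermacra-4Z,10(14)-dien-12,6-olide | C1C(=O)O[C@@H]2/C=C(/C)[C@@H](O[Si](C)(C)C(C)(C)C)[C@@H](O)CC(=C)[C@@H](O[Si](C)(C)C(C)(C)C)C[C@@H]12 | intermediate
32 | (2S,3R,6S,7S,9S)-2,3,9-trihydroxygermacra-4Z,10(14)-dien-12,6-olide | C1C(=O)O[C@@H]2/C=C(/C)[C@@H](O)[C@@H](O)CC(=C)[C@@H](O)C[C@@H]12 | intermediate
33 | (2S,3R,6S,7S,9S)-9-hydroxy-2,3-(isopropylidenedioxy)germacra-4Z,10(14)-dien-12,6-olide | C1C(=O)O[C@@H]2/C=C(/C)[C@H]3OC(C)(C)O[C@H]3CC(=C)[C@@H](O)C[C@@H]12 | intermediate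
34 | (2S,3R,6S,7S,9S,10R)-9-hydroxy-2,3-(isopropylidenedioxy)germacr-4Z-en-12,6-olide | C1C(=O)O[C@@H]2/C=C(/C)[C@H]3OC(C)(C)O[C@H]3C[C@@H](C)[C@@H](O)C[C@@H]12 | intermediate
35 | (2S,3R,6S,7S,9S,10R)-13-(dimethylamino)-9-hydroxy-2,3-(isopropylidenedioxy)germacr-4Z-en-12,6-olide (C11 epimers) | CN(C)CC1C(=O)O[C@@H]2/C=C(/C)[C@H]3OC(C)(C)O[C@H]3C[C@@H](C)[C@@H](O)C[C@@H]12 | intermediate
36 | N-methyl quaternary ammonium iodide of 35 | C[N+](C)(C)CC1C(=O)O[C@@H]2/C=C(/C)[C@H]3OC(C)(C)O[C@H]3C[C@@H](C)[C@@H](O)C[C@@H]12.[I-] | intermediate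
37 | (2S,3R,6R,7S,9S,10R)-9-hydroxy-2,3-(isopropylidenedioxy)germacra-4Z,11(13)-dien-12,6-olide | C=C1C(=O)O[C@@H]2/C=C(/C)[C@H]3OC(C)(C)O[C@H]3C[C@@H](C)[C@@H](O)C[C@@H]12 | intermediate
38 | angelic acid, (Z)-2-methylbut-2-enoic acid | C/C=C(/C)C(=O)O | starting material
39 | angelic 2,4,6-trichlorobenzoic anhydride | C/C=C(/C)C(=O)OC(=O)c1c(Cl)cc(Cl)cc1Cl | intermediate
40 | (2S,3R,6R,7S,9S,10R)-9-(angeloyloxy)-2,3-(isopropylidenedioxy)germacra-4Z,11(13)-dien-12,6-olide | C=C1C(=O)O[C@@H]2/C=C(/C)[C@H]3OC(C)(C)O[C@H]3C[C@@H](C)[C@@H](OC(=O)/C(C)=C\C)C[C@@H]12 | intermediate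
41 | (2S,3R,6R,7S,9S,10R)-9-(angeloyloxy)-2,3-dihydroxygermacra-4Z,11(13)-dien-12,6-olide (CNP0229085.1) | C=C1C(=O)O[C@@H]2/C=C(/C)[C@@H](O)[C@@H](O)C[C@@H](C)[C@@H](OC(=O)/C(C)=C\C)C[C@@H]12 | target

## Step count and least certain steps

Total: 24 steps. Longest linear sequence: 23 steps from 1 (steps 1–3 and 5–24); step 4 is a one-step side branch.

**Step 17 (key step).** Two things can go wrong. Intermolecular allylation can outrun ring closure; this is met within the step by slow addition at high dilution. More likely, the ring-forming transition state, and not the acyclic Felkin–Anh preference, may decide the face of the aldehyde that is attacked, so that facial selectivity at C2 is poor or reversed. The fallback changes how C2 is secured and sets out from 29: the cyclisation is run as described and the wrongly configured alcohol, the (2R)-epimer F1, is inverted in a Mitsunobu reaction (4-nitrobenzoic acid, PPh3, DIAD, toluene, 0 °C) to the (2S)-4-nitrobenzoate F2. Brief methanolysis (K2CO3, MeOH, 0 °C) cleaves the activated ester faster than the lactone and comes back to 31.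

**Step 20.** The ring conformation may not allow the rotamer assumed for hydroxyl delivery, so hydrogen may reach the wrong face of C10=C14. The cationic catalyst may also isomerise the allylic alcohol. The fallback replaces hydroxyl delivery by steric shielding and sets out from 33: O9 is silylated (TBSOTf, 2,6-lutidine) to the silyl ether F3, which is hydrogenated with RhCl(PPh3)3 under H2 so that hydrogen arrives anti to the bulky silyloxy group and gives the saturated silyl ether F4. HF·pyridine then removes the silyl group and the route is rejoined at 34.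

**Step 12.** Facial selectivity in the addition to 22 may be only moderate, because the alkenylchromium reagent is not very sensitive to the α-alkoxy centre. The fallback sets C3 by reduction instead of by the carbon–carbon bond formation and sets out from 21: the coupling is run as in step 12 and the mixture of 24 and its (3S)-epimer F5 is oxidised (Dess–Martin periodinane) to the enone F6. Reduction with Zn(BH4)2 in Et2O at −30 °C, chelation-controlled by the dioxolane oxygen, gives the anti alcohol and returns to 24.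

**Step 11.** The iodo-ylide is formed in several stages and is only moderately reactive, so low conversion, erosion of the Z selectivity and partial epimerisation at C6 of the α-acyloxy aldehyde are all possible. The fallback builds the alkene in two stereodefined stages and sets out from 16: dibromo-olefination (CBr4, PPh3, CH2Cl2, 0 °C) gives the dibromoalkene F7. A trans-selective Negishi methylation (Me2Zn, PdCl2(DPEphos) cat., THF) replaces the bromine trans to C6 and gives the (Z)-bromoalkene F8. F8 enters the CrCl2/NiCl2 coupling with 22 in place of the iodide and comes back at 24.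

**Step 21.** The O9 alkoxide formed by the first equivalent of base may attack the lactone carbonyl (acyl migration to a six-membered lactone) before the enolate forms, or the dianion may aggregate and react incompletely. The fallback avoids the dianion and sets out from 34: O9 is capped (Et3SiOTf, 2,6-lutidine) as the triethylsilyl ether F9. The mono-enolate (LiN(i-Pr)2, then CH2=NMe2+ I−) gives the Mannich base F10, MeI gives the ammonium iodide F11, and NaHCO3 gives the silylated methylene lactone F12. HF·pyridine frees O9 and returns to 37.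

## Further compounds

F1 | step 17 | (2R,3R,6S,7S,9S)-3,9-bis(TBS-oxy)-2-hydroxygermacra-4Z,10(14)-dien-12,6-olide (C2 epimer of 31) | C1C(=O)O[C@@H]2/C=C(/C)[C@@H](O[Si](C)(C)C(C)(C)C)[C@H](O)CC(=C)[C@@H](O[Si](C)(C)C(C)(C)C)C[C@@H]12
F2 | step 17 | (2S)-4-nitrobenzoate of 31 | C1C(=O)O[C@@H]2/C=C(/C)[C@@H](O[Si](C)(C)C(C)(C)C)[C@@H](OC(=O)c3ccc(cc3)[N+](=O)[O-])CC(=C)[C@@H](O[Si](C)(C)C(C)(C)C)C[C@@H]12
F3 | step 20 | 9-O-TBS ether of 33 | C1C(=O)O[C@@H]2/C=C(/C)[C@H]3OC(C)(C)O[C@H]3CC(=C)[C@@H](O[Si](C)(C)C(C)(C)C)C[C@@H]12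
F4 | step 20 | 9-O-TBS ether of 34 | C1C(=O)O[C@@H]2/C=C(/C)[C@H]3OC(C)(C)O[C@H]3C[C@@H](C)[C@@H](O[Si](C)(C)C(C)(C)C)C[C@@H]12
F5 | step 12 | (3S)-epimer of 24 | C=C(COCc1ccc(OC)cc1)[C@@H](O[Si](C)(C)C(C)(C)C)C[C@H]1CC(=O)O[C@@H]1/C=C(/C)[C@H](O)[C@@H]2COC(C)(C)O2
F6 | step 12 | C3 ketone (Z-enone) derived from 24 | C=C(COCc1ccc(OC)cc1)[C@@H](O[Si](C)(C)C(C)(C)C)C[C@H]1CC(=O)O[C@@H]1/C=C(/C)C(=O)[C@@H]2COC(C)(C)O2
F7 | step 11 | (4S,5S)-4-[(2S)-2-(TBS-oxy)-3-[(PMB-oxy)methyl]but-3-en-1-yl]-5-(2,2-dibromovinyl)dihydrofuran-2(3H)-one | C=C(COCc1ccc(OC)cc1)[C@@H](O[Si](C)(C)C(C)(C)C)C[C@H]1CC(=O)O[C@@H]1C=C(Br)Br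
F8 | step 11 | (4S,5S)-4-[(2S)-2-(TBS-oxy)-3-[(PMB-oxy)methyl]but-3-en-1-yl]-5-[(Z)-2-bromoprop-1-en-1-yl]dihydrofuran-2(3H)-one | C=C(COCc1ccc(OC)cc1)[C@@H](O[Si](C)(C)C(C)(C)C)C[C@H]1CC(=O)O[C@@H]1/C=C(/C)Br
F9 | step 21 | 9-O-TES ether of 34 | C1C(=O)O[C@@H]2/C=C(/C)[C@H]3OC(C)(C)O[C@H]3C[C@@H](C)[C@@H](O[Si](CC)(CC)CC)C[C@@H]12
F10 | step 21 | 9-O-TES ether of 35 (C11 epimers) | CN(C)CC1C(=O)O[C@@H]2/C=C(/C)[C@H]3OC(C)(C)O[C@H]3C[C@@H](C)[C@@H](O[Si](CC)(CC)CC)C[C@@H]12
F11 | step 21 | 9-O-TES ether of 36 | C[N+](C)(C)CC1C(=O)O[C@@H]2/C=C(/C)[C@H]3OC(C)(C)O[C@H]3C[C@@H](C)[C@@H](O[Si](CC)(CC)CC)C[C@@H]12.[I-]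
F12 | step 21 | 9-O-TES ether of 37 | C=C1C(=O)O[C@@H]2/C=C(/C)[C@H]3OC(C)(C)O[C@H]3C[C@@H](C)[C@@H](O[Si](CC)(CC)CC)C[C@@H]12
A1 | alternative 1 | (2S,3R,6S,7S,10R)-2,3-(isopropylidenedioxy)-9-oxogermacr-4Z-en-12,6-olide (Z-cyclodec-4-en-9-one) | C1C(=O)O[C@@H]2/C=C(/C)[C@H]3OC(C)(C)O[C@H]3C[C@@H](C)C(=O)C[C@@H]12
A2 | alternative 2 | ten-membered C6 alcohol with 2,3-acetonide, 9-O-TBS ether and a 3-(PMB-oxy)prop-1-en-2-yl group on C7, configured as in 41 | O[C@@H]1/C=C(/C)[C@H]2OC(C)(C)O[C@H]2C[C@@H](C)[C@@H](O[Si](C)(C)C(C)(C)C)C[C@H]1C(=C)COCc1ccc(OC)cc1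
A3 | alternative 3 | (2S,3R,6R,7S,9S,10R)-9-(TBS-oxy)-2,3-(isopropylidenedioxy)germacra-4Z,11(13)-dien-12,6-olide | C=C1C(=O)O[C@@H]2/C=C(/C)[C@H]3OC(C)(C)O[C@H]3C[C@@H](C)[C@@H](O[Si](C)(C)C(C)(C)C)C[C@@H]12
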